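## Structural features

The target is a 7,9'-epoxylignan built on one oxolane ring (O1, C2–C5). C2 carries a 3,4,5-trimethoxyphenyl group directly, C3 a hydroxymethyl group (C9), C4 a 2,4,5-trimethoxybenzyl group through C7', and C5 is an unsubstituted methylene. C2, C3 and C4 are three contiguous stereocentres (2R,3R,4R), and all three substituents lie on the same face of the ring (2,3-cis and 3,4-cis), the most crowded arrangement. The C2–O1 bond is a benzylic ether activated by a very electron-rich arene, so acids can ionise it (epimerisation at C2) and hydrogenation catalysts can cleave it; both arenes are sensitive to oxidants and electrophiles. Whenever C9 is a carbonyl group, C3 is epimerisable and O1 can leave by β-elimination. The real difficulty is the all-cis array in one absolute sense: no centre can be set under equilibrating conditions, because equilibration would move at least the C3 substituent to the other face. The key step exploits the position of C3 between an oxygen-bearing benzylic carbon (C2) and a carbon (C4) that carries the benzylic carbon C7'. With C3 as a malonate carbon (C9 being one of its carboxyl groups), C2 is the β-carbon of an arylidene malonate that accepts O1, and O1–C5–C4–C7' is propargyl alcohol, whose alkyne accepts C3 at C4 and an aryl group at C7'.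

## Logic of the disconnections

**15 to 14.** No skeletal bond is cut; C9 is raised from the alcohol to the ester oxidation level. The ester is what remains of a malonate and prepares the next cut. The forward step needs hydride addition to be faster than enolisation, because the all-cis ester in 14 can epimerise at C3 or open by loss of O1.

**14 to 11 (through 13 and 12).** The C3–H bond is replaced by a C3–CO2H bond. C3 becomes a quaternary malonate carbon, which removes the need to control it early and turns it into a nucleophile for ring construction. The forward step breaks the C3–carboxyl bond homolytically and must deliver a hydrogen atom anti to both the C2 aryl and the C4 benzyl group. This is a kinetic outcome that places the ester on the crowded face.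

**11 to 10.** The acid is traced back to the second ethyl ester. The symmetric diester 10 has no stereocentre at C3 and comes from a symmetric malonate. The forward step has to stop at the half-acid.

**10 to 9.** Hydrogen is removed across C4–C7'. This deletes the C4 stereocentre and leaves a trisubstituted arylidene, the typical product of an alkyne carbopalladation. The forward hydrogenation must add to the face opposite the C2 aryl group and must spare the benzylic C2–O1 bond.

**9 to 3, 5 and 6 (through 8 and 7).** Three bonds are cut: O1–C2, C3–C4 and C7'–aryl. O1–C2 is an oxa-Michael bond, C3–C4 the attack of a malonate on a metal-bound alkyne, and C7'–aryl a reductive elimination. The ring, all carbons and the stereocentre C2 come from three achiral pieces. The forward step needs anti addition across the alkyne and a catalyst that selects one enantiomer of the equilibrating adduct 8.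

**3 to 1 and 2.** The C2=C3 double bond is cut as a Knoevenagel condensation. The aldehyde cannot enolise and the malonate is symmetric, so there is no selectivity problem.

**5 to 4.** The C–I bond is cut as an electrophilic iodination. The forward step relies on the position para to one methoxy group and ortho to another being by far the most activated.

## Other disconnections considered

**Alternative 1:** The cut goes through C2–C3 and O1–C5, with C5 at the carboxyl level and C7' as an exocyclic methylene. In the forward direction, 1 would be allylborated by the γ-substituted 2-alkoxycarbonyl allylboronate A2 under a chiral phosphoric acid. A closed chair with the aryl group equatorial should give the syn adduct, whose oxygen closes the cis lactone A1.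
- In its favour: this is a known class of catalytic enantioselective C–C bond formation. It sets C2 and C3 together in the required cis sense, and on precedent and security of absolute configuration it is better than the chosen plan. The later hydrogenation that sets C4 would be steered by two cis substituents and not one, which is equal or better.
- Against it: C7'–aryl is not formed in the key step and needs a Heck arylation with 5. C5 arrives as a carbonyl and must be deoxygenated, either by reduction to the diol and Williamson re-closure or by lactol reduction under Lewis acid, which threatens the ionisable C2–O1 bond. A silyl group must be carried and removed, and A2 needs its own synthesis with defined alkene geometry.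
- Comparison: the alternative forms two skeletal bonds and two stereocentres in a well-understood transition state. The chosen plan forms three bonds and one stereocentre by an unproven enantioselection. In step count the chosen plan is clearly shorter (7 steps against roughly 10 or more).

**Alternative 2:** The cut is C2–C3, with C9 tied back to C7' as a lactone. In the forward direction, Rh2(OAc)4 would convert the diazo lactone A4 into a rhodium carbene that inserts into the benzylic ether C–H bond. This closes the oxolane as the cis-fused furofuranone A3 with the C2 aryl endo.
- In its favour: the bicycle enforces the C3–C4 cis relationship, and the endo aryl gives the C2–C3 cis relationship, so the all-cis pattern would be set in one known type of reaction. C9 is already at a useful oxidation level, and the lactone C7'–O bond can be hydrogenolysed to the benzyl group, giving an acid identical with F4. In relative stereocontrol this alternative is better than the chosen plan, which needs two separate substrate-controlled hydrogen deliveries.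
- Against it: the absolute configuration must be built into A4, a trans-disubstituted lactone that needs an enantioselective synthesis, etherification and diazo transfer. The carbene meets two very electron-rich arenes and an ether oxygen, so Buchner-type addition and ylide formation compete with insertion. The final hydrogenolysis must distinguish the lactone C7'–O bond from the C2–O1 ether.
- Comparison: the C2–O1 hydrogenolysis risk is shared with the chosen plan, so on that point the two are equal. In step count and convergence the chosen plan is better, since A4 alone would take about as many steps as the whole chosen route.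

**Alternative 3:** The cut is O1–C5, with C2=C3 as an enol ether double bond and C4 carried from a cyclopropane. In the forward direction, NaI would open the acyl cyclopropane A6 at its unsubstituted carbon, and the keto ester enolate oxygen would displace iodide (5-exo-tet, a Cloke–Wilson-type ring expansion) to give the dihydrofuran A5.
- In its favour: the ring expansion is simple, catalytic in iodide and leaves the stereocentre untouched. C4 would be set at the outset by reagent control and not by relay from C2, which is equal or better than the chosen plan for that centre. Cis hydrogenation of A5 anti to the benzyl group would create C2 and C3 together and meet the chosen route at 14.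
- Against it: the C2=C3 bond of A5 is a tetrasubstituted push–pull alkene and a poor hydrogenation substrate. Forcing conditions would endanger the C2–O1 bond, and a single C4 substituent must enforce a fully cis product. Other reductions (hydride and protonation) would not secure C3. Enantiopure A6 needs several steps.
- Comparison: overall length would be similar to the chosen plan, so step economy is about equal. The key step forms one bond where the chosen plan forms three, and the hardest stereochemical task is moved to a difficult hydrogenation.

Key step: step 3

Assumption: the sense of induction of the chiral ligand in step 3 cannot be predicted, so the route is written for the CHIRAPHOS enantiomer that favours 9 in first trials. Ring atoms are numbered O1, C2 (aryl), C3 (bearing C9), C4 (bearing C7'), C5. The descriptor at C2 is S in 9–13, where the quaternary C3 outranks the aryl group, and R in 14 and 15, with no change in spatial arrangement.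

## Route

Step 1
Reactants: 1 3,4,5-trimethoxybenzaldehyde; 2 diethyl malonate
Product: 3 diethyl 2-[(3,4,5-trimethoxyphenyl)methylidene]propanedioate
Conditions: piperidine (cat.), AcOH (cat.), toluene, reflux, azeotropic removal of water
Reagents that add atoms: none
Why: Knoevenagel condensation of a non-enolisable aldehyde with a symmetric malonate; removal of water drives it to completion and only one alkene isomer is possible.

Step 2
Reactants: 4 1,2,4-trimethoxybenzene
Product: 5 1-iodo-2,4,5-trimethoxybenzene
Conditions: N-iodosuccinimide, CF3CO2H (cat.), MeCN, rt
Reagents that add atoms: N-iodosuccinimide, O=C1CCC(=O)N1I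
Why: Electrophilic aromatic iodination; C5 of 4 is para to one methoxy group and ortho to another, whereas C3 is flanked by two methoxy groups and C6 is activated by only one, so a single regioisomer is expected.

Step 3
Reactants: 3 diethyl 2-[(3,4,5-trimethoxyphenyl)methylidene]propanedioate; 5 1-iodo-2,4,5-trimethoxybenzene; 6 prop-2-yn-1-ol (propargyl alcohol)
Product: 9 diethyl (2S,4Z)-2-(3,4,5-trimethoxyphenyl)-4-[(2,4,5-trimethoxyphenyl)methylidene]oxolane-3,3-dicarboxylate, via lithium prop-2-yn-1-olate 7 (not isolated), via lithium malonate oxa-Michael adduct 8 (not isolated)
Conditions: 6, n-BuLi (1.0 equiv), THF, 0 °C; then 3, 5 (slow addition), Pd2(dba)3 (2.5 mol %), CHIRAPHOS (5.5 mol %; the enantiomer chosen to give (2S)-9), THF–DMSO, rt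
Reagents that add atoms: none
Why: Proposed new method: the closest known reaction type is the racemic palladium-catalysed three-component coupling of propargyl alkoxides, alkylidene malonates and aryl halides to 4-arylidene oxolanes, and the proposal is to make it enantioselective with a chiral bisphosphine on zerovalent palladium. Alkoxide 7 adds reversibly to the benzylidene carbon of 3 (O1–C2), so the two enantiomers of the stabilised malonate 8 interconvert by retro-oxa-Michael cleavage. Oxidative addition of 5 to the zerovalent palladium–bisphosphine complex gives an arylpalladium iodide that binds the alkyne of 8 after loss of iodide. The malonate carbon then attacks the internal alkyne carbon from the side opposite the metal, a 5-exo-dig closure that forms C3–C4 and the only ring. Reductive elimination from the cis aryl(vinyl)palladium species forms C7'–aryl with retention, which places the aryl trans to C3 (4Z) and returns zerovalent palladium. C2 is the only new stereocentre and is controlled by the catalyst alone: the chiral pocket must make cyclisation of one enantiomer of 8 faster than the other while retro-addition keeps them in equilibrium (a dynamic kinetic resolution), and the product cannot revert because C3 is quaternary. CHIRAPHOS is chosen as the chiral analogue of the 1,2-bis(diphenylphosphino)ethane-type chelates that support anti carbopalladation by malonates, and its P-phenyl groups lie close to the C2 aryl in the cyclisation transition state. The step also needs 5-exo over 6-endo attack (secured by the three-atom tether and the anti geometry), C-attack by the soft malonate in place of O–aryl or alkyne–aryl coupling, and equilibration faster than cyclisation (helped by the readily expelled stabilised malonate, the polar cosolvent and slow addition of 5).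

Step 4
Reactants: 9 diethyl (2S,4Z)-2-(3,4,5-trimethoxyphenyl)-4-[(2,4,5-trimethoxyphenyl)methylidene]oxolane-3,3-dicarboxylate
Product: 10 diethyl (2S,4R)-2-(3,4,5-trimethoxyphenyl)-4-[(2,4,5-trimethoxyphenyl)methyl]oxolane-3,3-dicarboxylate
Conditions: H2 (1 atm), 10% Pd/C, Ph2S (cat.), EtOAc, rt
Reagents that add atoms: none
Why: Heterogeneous catalytic hydrogenation adds both hydrogens syn to the face of the styrene-type alkene opposite the C2 aryl group, which sets C4 with the benzyl group cis to the aryl (4R). The sulfide-moderated catalyst should saturate the alkene while suppressing hydrogenolysis of the benzylic C2–O1 bond.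

Step 5
Reactants: 10 diethyl (2S,4R)-2-(3,4,5-trimethoxyphenyl)-4-[(2,4,5-trimethoxyphenyl)methyl]oxolane-3,3-dicarboxylate
Product: 11 (2S,3S,4R)-3-(ethoxycarbonyl)-2-(3,4,5-trimethoxyphenyl)-4-[(2,4,5-trimethoxyphenyl)methyl]oxolane-3-carboxylic acid
Conditions: KOH (1.1 equiv), EtOH–H2O, 40 °C; then 1 M HCl
Reagents that add atoms: potassium hydroxide, [K+].[OH-]
Why: Mono-saponification of a geminal diester; the first carboxylate repels further hydroxide, and the ester trans to the aryl and benzyl groups is the accessible one. The C3 configuration of 11 has no consequence, because either half-acid gives the same planar radical in step 6.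

Step 6
Reactants: 11 (2S,3S,4R)-3-(ethoxycarbonyl)-2-(3,4,5-trimethoxyphenyl)-4-[(2,4,5-trimethoxyphenyl)methyl]oxolane-3-carboxylic acid
Product: 14 ethyl (2R,3S,4R)-2-(3,4,5-trimethoxyphenyl)-4-[(2,4,5-trimethoxyphenyl)methyl]oxolane-3-carboxylate, via acid chloride 12 (not isolated), via Barton ester 13 (not isolated)
Conditions: (COCl)2, DMF (cat.), CH2Cl2, 0 °C to rt, evaporate; sodium 2-thioxopyridin-1(2H)-olate (C5H4NNaOS), DMAP (cat.), THF, 0 °C, dark; then (Me3Si)3SiH, hν (tungsten lamp), 0 °C
Reagents that add atoms: none
Why: Barton reductive decarboxylation: homolysis of the thiohydroxamate N–O bond and loss of CO2 give a planar tertiary α-ester radical at C3. The bulky, hydridic silane (polarity-matched to this electrophilic radical) should deliver hydrogen to the face opposite the cis C2 aryl and C4 benzyl groups, which leaves the ester cis to both (3S), the kinetic all-cis outcome.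

Step 7
Reactants: 14 ethyl (2R,3S,4R)-2-(3,4,5-trimethoxyphenyl)-4-[(2,4,5-trimethoxyphenyl)methyl]oxolane-3-carboxylate
Product: 15 [(2R,3R,4R)-2-(3,4,5-trimethoxyphenyl)-4-[(2,4,5-trimethoxyphenyl)methyl]oxolan-3-yl]methanol
Conditions: LiAlH4, THF, 0 °C; then H2O, aq. NaOH
Reagents that add atoms: none
Why: Hydride reduction of the ester to the primary alcohol; at 0 °C, addition to the carbonyl is much faster than enolisation, so C3 should neither epimerise nor lose O1 by β-elimination. No other group is reducible.

## Compound list

1 | 3,4,5-trimethoxybenzaldehyde | COc1cc(C=O)cc(OC)c1OC | starting material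
2 | diethyl malonate (diethyl propanedioate) | CCOC(=O)CC(=O)OCC | starting material
3 | diethyl 2-[(3,4,5-trimethoxyphenyl)methylidene]propanedioate | CCOC(=O)C(=Cc1cc(OC)c(OC)c(OC)c1)C(=O)OCC | intermediate
4 | 1,2,4-trimethoxybenzene | COc1ccc(OC)c(OC)c1 | starting material
5 | 1-iodo-2,4,5-trimethoxybenzene | COc1cc(OC)c(I)cc1OC | intermediate
6 | prop-2-yn-1-ol (propargyl alcohol) | C#CCO | starting material
7 | lithium prop-2-yn-1-olate | [Li+].[O-]CC#C | intermediate
8 | lithium salt of the malonate carbanion of diethyl 2-[(prop-2-yn-1-yloxy)(3,4,5-trimethoxyphenyl)methyl]propanedioate (both enantiomers, in equilibrium) | [Li+].CCOC(=O)[C-](C(=O)OCC)C(OCC#C)c1cc(OC)c(OC)c(OC)c1 | intermediate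
9 | diethyl (2S,4Z)-2-(3,4,5-trimethoxyphenyl)-4-[(2,4,5-trimethoxyphenyl)methylidene]oxolane-3,3-dicarboxylate | O1[C@@H](c2cc(OC)c(OC)c(OC)c2)C(C(=O)OCC)(C(=O)OCC)/C(=C/c2cc(OC)c(OC)cc2OC)C1 | intermediate
10 | diethyl (2S,4R)-2-(3,4,5-trimethoxyphenyl)-4-[(2,4,5-trimethoxyphenyl)methyl]oxolane-3,3-dicarboxylate (aryl and benzyl cis) | COc1cc(OC)c(OC)cc1C[C@H]1CO[C@@H](c2cc(OC)c(OC)c(OC)c2)C1(C(=O)OCC)C(=O)OCC | intermediate
11 | (2S,3S,4R)-3-(ethoxycarbonyl)-2-(3,4,5-trimethoxyphenyl)-4-[(2,4,5-trimethoxyphenyl)methyl]oxolane-3-carboxylic acid (acid trans to aryl and benzyl) | COc1cc(OC)c(OC)cc1C[C@H]1CO[C@@H](c2cc(OC)c(OC)c(OC)c2)[C@@]1(C(=O)O)C(=O)OCC | intermediate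
12 | ethyl (2S,3R,4R)-3-(chlorocarbonyl)-2-(3,4,5-trimethoxyphenyl)-4-[(2,4,5-trimethoxyphenyl)methyl]oxolane-3-carboxylate | COc1cc(OC)c(OC)cc1C[C@H]1CO[C@@H](c2cc(OC)c(OC)c(OC)c2)[C@@]1(C(Cl)=O)C(=O)OCC | intermediate
13 | 3-ethyl 3-(2-thioxopyridin-1(2H)-yl) (2S,3R,4R)-2-(3,4,5-trimethoxyphenyl)-4-[(2,4,5-trimethoxyphenyl)methyl]oxolane-3,3-dicarboxylate (Barton ester) | COc1cc(OC)c(OC)cc1C[C@H]1CO[C@@H](c2cc(OC)c(OC)c(OC)c2)[C@@]1(C(=O)On3ccccc3=S)C(=O)OCC | intermediate
14 | ethyl (2R,3S,4R)-2-(3,4,5-trimethoxyphenyl)-4-[(2,4,5-trimethoxyphenyl)methyl]oxolane-3-carboxylate (all-cis) | COc1cc(OC)c(OC)cc1C[C@H]1CO[C@@H](c2cc(OC)c(OC)c(OC)c2)[C@H]1C(=O)OCC | intermediate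
15 | [(2R,3R,4R)-2-(3,4,5-trimethoxyphenyl)-4-[(2,4,5-trimethoxyphenyl)methyl]oxolan-3-yl]methanol (all-cis) | COc1cc(OC)c(OC)cc1C[C@H]1CO[C@@H](c2cc(OC)c(OC)c(OC)c2)[C@H]1CO | target

## Step count and least certain steps

Total step count: 7. Longest linear sequence: 6 steps (steps 1, 3, 4, 5, 6, 7); step 2 is a one-step side branch.

**Step 3 (key step, proposed new method).** The cyclisation may fail to distinguish the two equilibrating enantiomers of 8, or it may outrun their interconversion so that no dynamic resolution operates. Direct coupling of the alkoxide or the terminal alkyne with the arylpalladium species may also compete.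
Fallback (known chemistry, resolution in place of asymmetric catalysis): setting out from 3, 5 and 6, the coupling would be run in its racemic form with an achiral catalyst (PdCl2(PPh3)2 reduced in situ by n-BuLi to zerovalent palladium, THF–DMSO, rt). This would give racemic diethyl (4Z)-2-(3,4,5-trimethoxyphenyl)-4-[(2,4,5-trimethoxyphenyl)methylidene]oxolane-3,3-dicarboxylate F1. The enantiomers would be separated by preparative chromatography on a chiral stationary phase, and the (2S) enantiomer rejoins the route at 9.

**Step 4.** Facial selectivity may be poor, because the only control element is the C2 aryl group two bonds away across a quaternary carbon with an ester on each face. Hydrogenolysis of the activated C2–O1 bond is the second danger.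
Fallback (chelation-directed delivery in place of steric approach to a surface): setting out from 9, the ester trans to the aryl group would be saponified first (KOH, EtOH–H2O) to give (2S,3S,4Z)-3-(ethoxycarbonyl)-2-(3,4,5-trimethoxyphenyl)-4-[(2,4,5-trimethoxyphenyl)methylidene]oxolane-3-carboxylic acid F2. Its carboxylate would then direct a cationic rhodium catalyst ([Rh(nbd)(dppb)]BF4, H2 under pressure, Et3N, MeOH) to its own face, which is the face opposite the aryl group. This homogeneous catalyst has little tendency to cleave benzylic ethers, and the route is rejoined at 11.

**Step 5.** The two esters may not be differentiated. Attack at the neopentyl-like quaternary centre may be too slow, or hydrolysis may run on to the diacid.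
Fallback (no differentiation needed; ionic decarboxylation): setting out from 10, both esters would be saponified (excess KOH, EtOH–H2O, reflux; HCl) to (2S,4R)-2-(3,4,5-trimethoxyphenyl)-4-[(2,4,5-trimethoxyphenyl)methyl]oxolane-3,3-dicarboxylic acid F3. Thermal decarboxylation (xylene, 140 °C) passes through an enediol that should be protonated at C3 from the open face, giving the all-cis (2R,3S,4R)-2-(3,4,5-trimethoxyphenyl)-4-[(2,4,5-trimethoxyphenyl)methyl]oxolane-3-carboxylic acid F4. Reduction with BH3·THF then leads directly to 15.

**Step 6.** Hydrogen transfer to the hindered, electrophilic tertiary radical may be slow. Capture of the radical by the thiocarbonyl group of the Barton ester, or erosion of facial control, could then compete, and acylation of the hindered acid may be sluggish.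
Fallback (reductive single-electron activation without a thiocarbonyl group): setting out from 11, coupling with N-hydroxyphthalimide (N,N'-diisopropylcarbodiimide, DMAP, CH2Cl2) would give 3-ethyl 3-(1,3-dioxoisoindolin-2-yl) (2S,3R,4R)-2-(3,4,5-trimethoxyphenyl)-4-[(2,4,5-trimethoxyphenyl)methyl]oxolane-3,3-dicarboxylate F5. Visible-light reduction with diethyl 2,6-dimethyl-1,4-dihydropyridine-3,5-dicarboxylate and Ru(bpy)3Cl2 (cat.) generates the same C3 radical and supplies the hydrogen atom from a hydridic C–H donor, so the route is rejoined at 14.

## Further compounds

F1 | step 3 | diethyl (4Z)-2-(3,4,5-trimethoxyphenyl)-4-[(2,4,5-trimethoxyphenyl)methylidene]oxolane-3,3-dicarboxylate, racemate | O1C(c2cc(OC)c(OC)c(OC)c2)C(C(=O)OCC)(C(=O)OCC)/C(=C/c2cc(OC)c(OC)cc2OC)C1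
F2 | step 4 | (2S,3S,4Z)-3-(ethoxycarbonyl)-2-(3,4,5-trimethoxyphenyl)-4-[(2,4,5-trimethoxyphenyl)methylidene]oxolane-3-carboxylic acid | O1[C@@H](c2cc(OC)c(OC)c(OC)c2)[C@@](C(=O)O)(C(=O)OCC)/C(=C/c2cc(OC)c(OC)cc2OC)C1
F3 | step 5 | (2S,4R)-2-(3,4,5-trimethoxyphenyl)-4-[(2,4,5-trimethoxyphenyl)methyl]oxolane-3,3-dicarboxylic acid | COc1cc(OC)c(OC)cc1C[C@H]1CO[C@@H](c2cc(OC)c(OC)c(OC)c2)C1(C(=O)O)C(=O)O
F4 | step 5 | (2R,3S,4R)-2-(3,4,5-trimethoxyphenyl)-4-[(2,4,5-trimethoxyphenyl)methyl]oxolane-3-carboxylic acid (all-cis) | COc1cc(OC)c(OC)cc1C[C@H]1CO[C@@H](c2cc(OC)c(OC)c(OC)c2)[C@H]1C(=O)O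
F5 | step 6 | 3-ethyl 3-(1,3-dioxoisoindolin-2-yl) (2S,3R,4R)-2-(3,4,5-trimethoxyphenyl)-4-[(2,4,5-trimethoxyphenyl)methyl]oxolane-3,3-dicarboxylate | COc1cc(OC)c(OC)cc1C[C@H]1CO[C@@H](c2cc(OC)c(OC)c(OC)c2)[C@@]1(C(=O)ON3C(=O)c4ccccc4C3=O)C(=O)OCC
A1 | alternative 1 | (4R,5R)-4-({[tert-butyl(dimethyl)silyl]oxy}methyl)-3-methylidene-5-(3,4,5-trimethoxyphenyl)oxolan-2-one (cis) | O=C1O[C@@H](c2cc(OC)c(OC)c(OC)c2)[C@@H](CO[Si](C)(C)C(C)(C)C)C1=C
A2 | alternative 1 | methyl (2E)-4-{[tert-butyl(dimethyl)silyl]oxy}-2-[(4,4,5,5-tetramethyl-1,3,2-dioxaborolan-2-yl)methyl]but-2-enoate | COC(=O)/C(CB1OC(C)(C)C(C)(C)O1)=C/CO[Si](C)(C)C(C)(C)C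
A3 | alternative 2 | cis-fused 2-endo-(3,4,5-trimethoxyphenyl)-6-exo-(2,4,5-trimethoxyphenyl)-3,7-dioxabicyclo[3.3.0]octan-8-one | O1[C@@H](c3cc(OC)c(OC)c(OC)c3)[C@H]2C(=O)O[C@H](c3cc(OC)c(OC)cc3OC)[C@H]2C1
A4 | alternative 2 | trans-3-diazo-5-(2,4,5-trimethoxyphenyl)-4-{[(3,4,5-trimethoxyphenyl)methoxy]methyl}oxolan-2-one | O=C1O[C@H](c2cc(OC)c(OC)cc2OC)[C@@H](COCc2cc(OC)c(OC)c(OC)c2)C1=[N+]=[N-]
A5 | alternative 3 | ethyl (4R)-2-(3,4,5-trimethoxyphenyl)-4-[(2,4,5-trimethoxyphenyl)methyl]-4,5-dihydrofuran-3-carboxylate | O1C(c2cc(OC)c(OC)c(OC)c2)=C(C(=O)OCC)[C@@H](Cc2cc(OC)c(OC)cc2OC)C1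
A6 | alternative 3 | ethyl (2S)-1-(3,4,5-trimethoxybenzoyl)-2-[(2,4,5-trimethoxyphenyl)methyl]cyclopropane-1-carboxylate (either configuration at C1) | CCOC(=O)C1(C(=O)c2cc(OC)c(OC)c(OC)c2)C[C@@H]1Cc1cc(OC)c(OC)cc1OC
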